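**Retrosynthetic overview**
1. Target 24 comes from 22. Both aryl sulfates are carried as aryl fluorosulfates and the carbinol as its trifluoroacetate, and one basic glycolysis unmasks all three.
2. Rings C and D (right decalin, four stereocentres) come from one proton-initiated chair–chair bicyclisation of the (13Z,17E,21E)-triene 21. Ring C closes first, then ring D. Rings A/B come intact from sclareolide and ring E from hydroquinone.
3. The C12–C13 bond comes from a Negishi union of homodrimanyl iodide 6 with (Z)-vinyl iodide 19. The Z geometry is what later places the large chain axial on C13.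
4. Key disconnection: the axial tertiary C8–O bond. It is made by thermodynamically controlled breaking and re-forming of this C–O bond (8α to 8β) on ambradiol bis(trifluoroacetate).
5. 19 comes from farnesol (terminal cleavage, Z-iodo-olefination), hydroquinone and SO2F2.

Numbering: C1–C12 as in labdanes for the sclareolide half. C13–C23 then run along the chain to the benzylic CH2 (C23). Methyl groups are named by the carbon that bears them.

Assumption: the bis(hydrogen sulfate) drawn is generated as its caesium salt and written in neutral form after cold acid work-up; the (R)-acid of step 10 is taken to give the 17β-methyl series, otherwise its (S)-antipode is used.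

Step 1
Reactants: 1 (+)-sclareolide
Product: 2 ambradiol; (5S,8R,9R,10S)-13,14,15,16-tetranorlabdane-8,12-diol (8α-OH equatorial; 8-CH3 β-axial)
Conditions: LiAlH4, THF, 0 °C to rt
Reagents that add atoms: none
Why: Hydride reduction of the γ-lactone to the 1,4-diol touches no stereocentre, so C5, C9 and C10 are carried over from 1.

Step 2
Reactants: 2 ambradiol
Product: 5 (5S,8S,9R,10S)-12-hydroxy-13,14,15,16-tetranorlabdan-8-yl trifluoroacetate (8β-ester axial; 8-CH3 α-equatorial), via 8α-bis(trifluoroacetate) 3 (not isolated), via 8β-bis(trifluoroacetate) 4 (not isolated)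
Conditions: (CF3CO)2O (3 equiv), CF3CO2H–CH2Cl2 (1:1), 0 °C; CF3SO3H (2 mol%), −20 °C, 16 h; pyridine (5 mol%), evaporate; MeOH, 0 °C, 1 h
Reagents that add atoms: trifluoroacetic anhydride O=C(OC(=O)C(F)(F)F)C(F)(F)F; trifluoroacetic acid OC(=O)C(F)(F)F
Why: Proposed new method: thermodynamic stereo-editing of a tertiary carbinol by reversible C–O heterolysis, in which both hydroxyls are first acylated (3), the tertiary C8–O bond (the primary ester cannot ionise) then breaks and re-forms repeatedly in the strongly ionising, weakly nucleophilic CF3CO2H medium via the C8 cation and alkenes that re-add CF3CO2H in the Markovnikov sense, so the new C8–O bond is placed under thermodynamic control that favours the axial 8β-ester with equatorial methyl (4) by about 2 kcal/mol because the syn-diaxial 8-CH3/10-CH3 contact of 3 is traded for a smaller O/CH3 contact, and methanol finally cleaves only the unhindered primary ester; the closest known reaction types are the acid-mediated C8 epimerisation of sclareolide to its cis-lactone and the Markovnikov addition of CF3CO2H to alkenes.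

Step 3
Reactants: 5 8β-trifluoroacetoxy alcohol
Product: 6 (5S,8S,9R,10S)-12-iodo-13,14,15,16-tetranorlabdan-8-yl trifluoroacetate
Conditions: I2, PPh3, imidazole, CH2Cl2, 0 °C
Reagents that add atoms: iodine [I][I]
Why: Appel-type (Garegg–Samuelsson) iodination is an SN2 reaction at the primary carbinol, and the acylated tertiary oxygen cannot close the ambrox-type tetrahydrofuran.

Step 4
Reactants: 7 (2E,6E)-farnesol
Product: 9 (2E,6E)-10,11-epoxyfarnesol (racemic at C10), via terminal bromohydrin 8 (not isolated)
Conditions: NBS, THF–H2O, 0 °C; then K2CO3, MeOH, rt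
Reagents that add atoms: water O
Why: This is the van Tamelen terminal bromohydrin formation (in aqueous THF only the terminal alkene of the coiled chain is exposed) followed by intramolecular Williamson closure, and the new centre is racemic and is destroyed in step 5.

Step 5
Reactants: 9 10,11-epoxyfarnesol
Product: 11 (4E,8E)-10-hydroxy-4,8-dimethyldeca-4,8-dienal, via vicinal triol 10 (not isolated)
Conditions: H5IO6, THF–H2O, 0 °C
Reagents that add atoms: none
Why: Acidic epoxide hydrolysis and Malaprade glycol cleavage occur in one pot and leave both E-alkenes and the allylic alcohol untouched.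

Step 6
Reactants: 11 hydroxy aldehyde; 12 ethyltriphenylphosphonium iodide
Product: 16 (2E,6E,10Z)-11-iodo-3,7-dimethyldodeca-2,6,10-trien-1-ol, via ethylidenetriphenylphosphorane 13 (not isolated), via (1-iodoethyl)triphenylphosphonium iodide 14 (not isolated), via (1-iodoethylidene)triphenylphosphorane 15 (not isolated)
Conditions: 12 (3 equiv), n-BuLi, THF, 0 °C; I2, −78 °C; NaN(SiMe3)2, −20 °C; then 11, −78 to −20 °C
Reagents that add atoms: iodine [I][I]
Why: In this Stork–Zhao-type Wittig iodo-olefination the kinetic cis-oxaphosphetane gives the (Z)-2-iodoalkene (iodine cis to the chain), the excess ylide covers the free hydroxyl, and the minor E isomer is removed by chromatography.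

Step 7
Reactants: 16 (Z)-vinyl iodide allylic alcohol; 17 hydroquinone
Product: 18 2-[(2E,6E,10Z)-11-iodo-3,7-dimethyldodeca-2,6,10-trienyl]benzene-1,4-diol
Conditions: 17 (4 equiv), BF3·OEt2 (0.5 equiv), 1,4-dioxane, rt
Reagents that add atoms: none
Why: In this Friedel–Crafts allylation BF3 ionises the primary allylic alcohol and the excess symmetric hydroquinone attacks the unhindered allyl terminus, which gives the linear 2-substituted product with the E-alkene kept.

Step 8
Reactants: 18 prenylated hydroquinone
Product: 19 2-[(2E,6E,10Z)-11-iodo-3,7-dimethyldodeca-2,6,10-trienyl]-1,4-phenylene bis(fluorosulfate)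
Conditions: SO2F2 (balloon), Et3N, CH2Cl2, rt
Reagents that add atoms: sulfuryl fluoride O=S(=O)(F)F
Why: Sulfur–fluoride exchange of both phenols installs acid-stable masked sulfates that make ring E electron-poor and remove every oxygen nucleophile before step 10.

Step 9
Reactants: 6 homodrimanyl iodide; 19 (Z)-vinyl iodide
Product: 21 (13Z,17E,21E)-triene; 2-{(2E,6E,10Z)-3,7,11-trimethyl-13-[(5S,8S,9R,10S)-8-trifluoroacetoxy-11,12,13,14,15,16-hexanorlabdan-9-yl]trideca-2,6,10-trienyl}-1,4-phenylene bis(fluorosulfate), via alkylzinc iodide 20 (not isolated)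
Conditions: 6, Zn dust, LiCl, THF, 30 °C; then 19, PdCl2(dppf) (3 mol%), THF, rt
Reagents that add atoms: none
Why: In this Negishi coupling zinc insertion tolerates the ester, zerovalent palladium inserts into the C(sp2)–I bond far faster than into an aryl fluorosulfate, and the coupling retains the alkene geometry, so C12 ends up cis to C15 (13Z).

Step 10
Reactants: 21 triene
Product: 22 bicyclised 8β-trifluoroacetate bis(fluorosulfate) (C12 chain β-axial and 13-CH3 α-equatorial; 18α-H; 17β-CH3; 22α-H with β-equatorial arylmethyl; C20=C21 alkene)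
Conditions: (R)-2-(2-fluorobenzyloxy)-2′-hydroxy-1,1′-binaphthyl·SnCl4 (2 equiv), toluene, −78 °C, 3 d; Et3N quench
Reagents that add atoms: none
Why: In this Lewis acid-assisted chiral Brønsted acid (LBA) induced biomimetic polyene cyclisation the bulky chiral proton source attacks C14 of the 13Z-alkene (its open CH3/H edge resembles a terminal prenyl group, both E-alkenes carry a chain on each edge and C21=C22 is further deactivated by the electron-poor benzyl group), C18 adds to C13 anti to the proton and C22 adds to C17 through a chair–chair array, so the Z geometry places C12 axial (β, cis to 17-CH3) and 13-CH3 equatorial, the E geometries give the trans fusion (18α-H, 17β-CH3) and the equatorial 22β-arylmethyl group, the acid antipode fixes the absolute sense, and loss of the axial 20-H gives the trisubstituted alkene because neither the fluorosulfates nor the trifluoroacetate can trap a cation.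

Step 11
Reactants: 22 bicyclised precursor
Product: 24 target CNP0471499.2, via bis(2-hydroxyethyl sulfate) 23 (not isolated)
Conditions: Cs2CO3, HOCH2CH2OH–THF, rt; then cold 0.5 M HCl, n-BuOH extraction
Reagents that add atoms: ethylene glycol OCCO
Why: In this basic glycolysis of aryl fluorosulfates glycolate displaces fluoride at sulfur, the 2-hydroxyethyl sulfate diester 23 expels oxirane to leave the aryl sulfate monoester, and the same medium transesterifies the labile trifluoroacetate, so the hindered tertiary alcohol never meets a sulfating agent and no stereocentre is touched.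

**Compound list**
1 | (+)-sclareolide (trans-lactone, 8α-O) | O=C1C[C@@H]2[C@@]3(C)CCCC(C)(C)[C@@H]3CC[C@@]2(C)O1 | starting material
2 | ambradiol (8α-OH) | OCC[C@@H]1[C@@]2(C)CCCC(C)(C)[C@@H]2CC[C@@]1(C)O | intermediate
3 | ambradiol 8α,12-bis(trifluoroacetate) | O=C(OCC[C@@H]1[C@@]2(C)CCCC(C)(C)[C@@H]2CC[C@@]1(C)OC(=O)C(F)(F)F)C(F)(F)F | intermediate
4 | 8-epi-ambradiol 8β,12-bis(trifluoroacetate) | O=C(OCC[C@@H]1[C@@]2(C)CCCC(C)(C)[C@@H]2CC[C@]1(C)OC(=O)C(F)(F)F)C(F)(F)F | intermediate
5 | 12-hydroxy-13,14,15,16-tetranorlabdan-8β-yl trifluoroacetate | OCC[C@@H]1[C@@]2(C)CCCC(C)(C)[C@@H]2CC[C@]1(C)OC(=O)C(F)(F)F | intermediate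
6 | 12-iodo-13,14,15,16-tetranorlabdan-8β-yl trifluoroacetate | [I]CC[C@@H]1[C@@]2(C)CCCC(C)(C)[C@@H]2CC[C@]1(C)OC(=O)C(F)(F)F | intermediate
7 | (2E,6E)-farnesol | CC(C)=CCC/C(C)=C/CC/C(C)=C/CO | starting material
8 | 10-bromo-11-hydroxy-10,11-dihydrofarnesol (racemic) | CC(C)(O)C(Br)CC/C(C)=C/CC/C(C)=C/CO | intermediate
9 | (2E,6E)-10,11-epoxyfarnesol (racemic) | CC1(C)OC1CC/C(C)=C/CC/C(C)=C/CO | intermediate
10 | (2E,6E)-10,11-dihydroxy-10,11-dihydrofarnesol (racemic) | CC(C)(O)C(O)CC/C(C)=C/CC/C(C)=C/CO | intermediate
11 | (4E,8E)-10-hydroxy-4,8-dimethyldeca-4,8-dienal | O=CCC/C(C)=C/CC/C(C)=C/CO | intermediate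
12 | ethyltriphenylphosphonium iodide | CC[P+](c1ccccc1)(c1ccccc1)c1ccccc1.[I-] | starting material
13 | ethylidenetriphenylphosphorane | CC=P(c1ccccc1)(c1ccccc1)c1ccccc1 | intermediate
14 | (1-iodoethyl)triphenylphosphonium iodide (racemic) | CC([I])[P+](c1ccccc1)(c1ccccc1)c1ccccc1.[I-] | intermediate
15 | (1-iodoethylidene)triphenylphosphorane | CC([I])=P(c1ccccc1)(c1ccccc1)c1ccccc1 | intermediate
16 | (2E,6E,10Z)-11-iodo-3,7-dimethyldodeca-2,6,10-trien-1-ol | C/C([I])=C/CC/C(C)=C/CC/C(C)=C/CO | intermediate
17 | hydroquinone | Oc1ccc(O)cc1 | starting material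
18 | 2-[(2E,6E,10Z)-11-iodo-3,7-dimethyldodeca-2,6,10-trienyl]benzene-1,4-diol | C/C([I])=C/CC/C(C)=C/CC/C(C)=C/Cc1cc(O)ccc1O | intermediate
19 | bis(fluorosulfate) of 18 | C/C([I])=C/CC/C(C)=C/CC/C(C)=C/Cc1cc(OS(=O)(=O)F)ccc1OS(=O)(=O)F | intermediate
20 | (8β-trifluoroacetoxy-13,14,15,16-tetranorlabdan-12-yl)zinc iodide | [I][Zn]CC[C@@H]1[C@@]2(C)CCCC(C)(C)[C@@H]2CC[C@]1(C)OC(=O)C(F)(F)F | intermediate
21 | (13Z,17E,21E)-triene, 8β-trifluoroacetate, bis(fluorosulfate) | C/C(CC[C@@H]1[C@@]2(C)CCCC(C)(C)[C@@H]2CC[C@]1(C)OC(=O)C(F)(F)F)=C/CC/C(C)=C/CC/C(C)=C/Cc1cc(OS(=O)(=O)F)ccc1OS(=O)(=O)F | intermediate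
22 | bicyclised 8β-trifluoroacetate bis(fluorosulfate) | CC1=CC[C@H]2[C@@](C)(CC[C@@H]3[C@@]4(C)CCCC(C)(C)[C@@H]4CC[C@]3(C)OC(=O)C(F)(F)F)CCC[C@]2(C)[C@H]1Cc1cc(OS(=O)(=O)F)ccc1OS(=O)(=O)F | intermediate
23 | 8β-alcohol bis(2-hydroxyethyl sulfate) diester | CC1=CC[C@H]2[C@@](C)(CC[C@@H]3[C@@]4(C)CCCC(C)(C)[C@@H]4CC[C@]3(C)O)CCC[C@]2(C)[C@H]1Cc1cc(OS(=O)(=O)OCCO)ccc1OS(=O)(=O)OCCO | intermediate
24 | CNP0471499.2 | CC1=CC[C@H]2[C@@](C)(CC[C@@H]3[C@@]4(C)CCCC(C)(C)[C@@H]4CC[C@]3(C)O)CCC[C@]2(C)[C@H]1Cc1cc(OS(=O)(=O)O)ccc1OS(=O)(=O)O | target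

**Total step count:** 11. **Longest linear sequence:** 8 (steps 4–11).

**Three steps most likely to fail**

Step 2 (the proposed new step). The equilibrium may rest on the Δ7/Δ8 alkenes instead of the ester. The C8 cation may also undergo hydride or methyl shifts, or scramble C9. The fallback uses known chemistry and sets out from 1. Concentrated H2SO4 in HCO2H at rt ionises the lactone C8–O bond, and the carboxyl group re-closes it from the β face to give the cis-lactone 8-epi-sclareolide F1. LiAlH4 reduces this to 8-epi-ambradiol F2. (CF3CO)2O/pyridine at 0 °C gives 4, and brief methanolysis comes back to the route at 5. This is one step longer.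

Step 9. Palladium could also insert into a fluorosulfate, or the alkylzinc could be lost by β-hydride elimination. The fallback reverses the order of events so that no fluorosulfate meets palladium, and it sets out from 16 and 20. The Negishi coupling is run on the free allylic alcohol with one extra equivalent of 20 and gives the triene allylic alcohol F3. BF3·OEt2 with excess hydroquinone at 0 °C gives the triene hydroquinone F4, because the allylic alcohol ionises far faster than the tertiary trifluoroacetate. SO2F2/Et3N then comes back to the route at 21.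

Step 10. Three things can go wrong:
- Protonation may start at C17=C18.
- Termination may give Δ21(methyl) or Δ21(22) alkene isomers.
- The tertiary ester may ionise.

The fallback changes the initiating electrophile from a proton to iodonium under non-acidic conditions, and it sets out from 21. N-Iodosuccinimide with a stoichiometric chiral BINOL-derived phosphoramidite (toluene, −40 °C) performs an enantioselective iodonium-initiated bicyclisation to the equatorial 14β-iodide F5. Bu3SnH/AIBN (benzene, 80 °C) removes the iodine and comes back to the route at 22.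

**Further compounds**
F1 | step 2 | 8-epi-sclareolide (cis-lactone, 8β-O, 8α-CH3) | O=C1C[C@@H]2[C@@]3(C)CCCC(C)(C)[C@@H]3CC[C@]2(C)O1
F2 | step 2 | 8-epi-ambradiol (8β-OH axial) | OCC[C@@H]1[C@@]2(C)CCCC(C)(C)[C@@H]2CC[C@]1(C)O
F3 | step 9 | (13Z,17E,21E)-triene allylic alcohol, 8β-trifluoroacetate | C/C(CC[C@@H]1[C@@]2(C)CCCC(C)(C)[C@@H]2CC[C@]1(C)OC(=O)C(F)(F)F)=C/CC/C(C)=C/CC/C(C)=C/CO
F4 | step 9 | (13Z,17E,21E)-triene hydroquinone, 8β-trifluoroacetate | C/C(CC[C@@H]1[C@@]2(C)CCCC(C)(C)[C@@H]2CC[C@]1(C)OC(=O)C(F)(F)F)=C/CC/C(C)=C/CC/C(C)=C/Cc1cc(O)ccc1O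
F5 | step 10 | 14β-iodo derivative of 22 (iodine equatorial) | CC1=CC[C@H]2[C@@](C)(CC[C@@H]3[C@@]4(C)CCCC(C)(C)[C@@H]4CC[C@]3(C)OC(=O)C(F)(F)F)[C@@H]([I])CC[C@]2(C)[C@H]1Cc1cc(OS(=O)(=O)F)ccc1OS(=O)(=O)F
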